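The plan cuts the O–C12 and C13–Br bonds of the 2,3,6,7-tetrahydrooxepine (ring O, C7–C12; chain numbered from the alkyne CH, C1, to the methyl, C15). It exploits the erythro pair C12–O/C13–Br (12R,13S) on the cis-2,7-disubstituted ring, which is what anti addition to an E olefin produces. One bromonium-induced 7-exo etherification should therefore close the ring, set C12 and C13, and introduce bromine as the last step. Its substrate is the open-chain C15 hydroxy acetate: (6S,7S), free O7–H, O6 acetylated, 3Z-enyne, 9Z and 12E olefins. This substrate comes from tartrate-derived (S,S)-diepoxybutane by two successive alkynyl openings, which also differentiate O6 from O7.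

Key step: step 13

Remark: commercial 1-bromopent-2-ene ("predominantly trans") is assumed to be the pure E isomer after fractional distillation. Locants C1–C15 always refer to the final chain.

Step 1
Reactants: 1 (4S,5S)-2,2-dimethyl-4,5-bis(tosyloxymethyl)-1,3-dioxolane
Product: 2 (2S,3S)-2,3-dihydroxybutane-1,4-diyl bis(4-methylbenzenesulfonate)
Conditions: 1 M HCl, EtOH, reflux
Reagents that add atoms: none
Why: Acid-catalysed acetal hydrolysis frees the 2,3-diol, while the primary tosylates and both carbinol centres (future C6 and C7) stay untouched.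

Step 2
Reactants: 2 (2S,3S)-2,3-dihydroxybutane-1,4-diyl bis(4-methylbenzenesulfonate)
Product: 3 (2S,2'S)-2,2'-bioxirane [(S,S)-diepoxybutane]
Conditions: KOH, H2O/Et2O, rt; distillation (closed apparatus, strong alkylating agent)
Reagents that add atoms: none
Why: A double intramolecular Williamson closure (3-exo-tet) displaces only the primary tosylates, so no C–O bond at a stereocentre breaks and the chiral-pool (S,S) configuration is carried over.

Step 3
Reactants: 4 (trimethylsilyl)acetylene; 5 (E)-1-bromopent-2-ene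
Product: 7 trimethyl[(E)-hept-4-en-1-yn-1-yl]silane, via trimethylsilylethynylmagnesium bromide 6 (not isolated)
Conditions: EtMgBr, THF, 0 °C to rt; CuBr·SMe2 (5 mol %), 5, 0 to 40 °C
Reagents that add atoms: none
Why: Copper(I)-catalysed allylic substitution of a primary allylic bromide by an alkynyl Grignard reagent runs mainly in the SN2 sense with retention of the E geometry, and the silyl cap prevents double allylation.

Step 4
Reactants: 7 trimethyl[(E)-hept-4-en-1-yn-1-yl]silane
Product: 8 (E)-hept-4-en-1-yne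
Conditions: K2CO3 (cat.), MeOH, rt; pentane extraction, distillation
Reagents that add atoms: none
Why: Base-catalysed protiodesilylation of the alkynyl–silicon bond is fast and too mild to isomerise the skipped enyne.

Step 5
Reactants: 8 (E)-hept-4-en-1-yne; 3 (2S,2'S)-2,2'-bioxirane
Product: 10 (1S,6E)-1-[(2S)-oxiran-2-yl]non-6-en-3-yn-1-ol, via lithium (E)-hept-4-en-1-ynide 9 (not isolated)
Conditions: n-BuLi, THF, −78 °C; BF3·OEt2; 3 (3 equiv), −78 °C; aqueous work-up, excess 3 distilled off
Reagents that add atoms: none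
Why: In this Yamaguchi–Hirao alkynylation the acetylide attacks the CH2 terminus (C8) of one oxirane, excess 3 favours single opening, the cold boron-bound alkoxide does not undergo Payne rearrangement, and no bond to C6 or C7 is touched.

Step 6
Reactants: 10 (1S,6E)-1-[(2S)-oxiran-2-yl]non-6-en-3-yn-1-ol
Product: 11 (1S,3Z,6E)-1-[(2S)-oxiran-2-yl]nona-3,6-dien-1-ol
Conditions: H2 (1 atm), Lindlar catalyst, quinoline, EtOAc, rt, stopped at one equivalent of H2
Reagents that add atoms: none
Why: Lindlar semihydrogenation adds H2 syn to the only alkyne present at this stage and sets the 9Z olefin, while the disubstituted E olefin and the oxirane survive the poisoned catalyst.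

Step 7
Reactants: 11 (1S,3Z,6E)-1-[(2S)-oxiran-2-yl]nona-3,6-dien-1-ol
Product: 12 tert-butyl(dimethyl){[(1S,3Z,6E)-1-[(2S)-oxiran-2-yl]nona-3,6-dien-1-yl]oxy}silane
Conditions: TBSCl, imidazole, DMF, rt
Reagents that add atoms: tert-butyldimethylsilyl chloride, CC(C)(C)[Si](C)(C)Cl
Why: Imidazole-promoted silylation masks O7, so the hydroxyl released by the next epoxide opening can only be O6, which is how the two oxygens are told apart.

Step 8
Reactants: 13 1,4-bis(trimethylsilyl)buta-1,3-diyne; 12 tert-butyl(dimethyl){[(1S,3Z,6E)-1-[(2S)-oxiran-2-yl]nona-3,6-dien-1-yl]oxy}silane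
Product: 15 (6S,7S,9Z,12E)-7-[(tert-butyldimethylsilyl)oxy]-1-(trimethylsilyl)pentadeca-9,12-diene-1,3-diyn-6-ol, via lithium 4-(trimethylsilyl)buta-1,3-diynide 14 (not isolated)
Conditions: 13, MeLi·LiBr, THF, 0 °C to rt; −78 °C, BF3·OEt2, then 12; aqueous work-up
Reagents that add atoms: none
Why: Monodesilylation of 13 gives a diynyl lithium whose Yamaguchi–Hirao opening at C5 installs C1–C4 in one bond and frees O6–H without touching C6, and this robust sp nucleophile is preferred to a Z-enynyl metal, whose vinyl halide precursor would tend to eliminate to the diyne.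

Step 9
Reactants: 15 (6S,7S,9Z,12E)-7-[(tert-butyldimethylsilyl)oxy]-1-(trimethylsilyl)pentadeca-9,12-diene-1,3-diyn-6-ol
Product: 17 (3Z,6S,7S,9Z,12E)-7-[(tert-butyldimethylsilyl)oxy]-1-(trimethylsilyl)pentadeca-3,9,12-trien-1-yn-6-ol, via C3-dicyclohexylboryl O6-borinate 16 (not isolated)
Conditions: Cy2BH (from cyclohexene, BH3·SMe2; 2.2 equiv), THF, 0 °C; AcOH, 0 °C to rt; aqueous work-up
Reagents that add atoms: none
Why: In this hydroboration–protonolysis of a 1-silyl-1,3-diyne the hindered dialkylborane adds syn to the alkyl-substituted triple bond (the silylated one is shielded and internal olefins react far more slowly), and acetolysis of the alkenyl C–B bond with retention gives the 3Z olefin.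

Step 10
Reactants: 17 (3Z,6S,7S,9Z,12E)-7-[(tert-butyldimethylsilyl)oxy]-1-(trimethylsilyl)pentadeca-3,9,12-trien-1-yn-6-ol
Product: 18 (3Z,6S,7S,9Z,12E)-7-[(tert-butyldimethylsilyl)oxy]pentadeca-3,9,12-trien-1-yn-6-ol
Conditions: K2CO3 (cat.), MeOH, 0 °C, short contact
Reagents that add atoms: none
Why: Base-catalysed protiodesilylation removes the alkynyl silane before any ester is present, and is fast enough at 0 °C that the secondary TBS ether neither cleaves nor migrates.

Step 11
Reactants: 18 (3Z,6S,7S,9Z,12E)-7-[(tert-butyldimethylsilyl)oxy]pentadeca-3,9,12-trien-1-yn-6-ol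
Product: 19 (3Z,6S,7S,9Z,12E)-7-[(tert-butyldimethylsilyl)oxy]pentadeca-3,9,12-trien-1-yn-6-yl acetate
Conditions: Ac2O, pyridine, DMAP (cat.), CH2Cl2, 0 °C to rt
Reagents that add atoms: acetic anhydride, CC(=O)OC(C)=O
Why: DMAP-catalysed acylation esterifies the only free hydroxyl (O6) with retention at C6 and leaves the terminal alkyne and the three olefins alone.

Step 12
Reactants: 19 (3Z,6S,7S,9Z,12E)-7-[(tert-butyldimethylsilyl)oxy]pentadeca-3,9,12-trien-1-yn-6-yl acetate
Product: 20 (3Z,6S,7S,9Z,12E)-7-hydroxypentadeca-3,9,12-trien-1-yn-6-yl acetate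
Conditions: HF·pyridine, pyridine, THF, 0 °C to rt; pH 7 work-up, used at once
Reagents that add atoms: none
Why: Fluoride-driven Si–O cleavage under weakly acidic conditions never generates a free alkoxide, so the 1,2-acetyl shift from O6 to O7 should stay slow and the acetate stays on O6.

Step 13
Reactants: 20 (3Z,6S,7S,9Z,12E)-7-hydroxypentadeca-3,9,12-trien-1-yn-6-yl acetate
Product: 22 (1S,3Z)-1-[(2S,7R)-7-[(1S)-1-bromopropyl]-2,3,6,7-tetrahydrooxepin-2-yl]hex-3-en-5-yn-1-yl acetate (target), via 12,13-bromonium ion 21 (not isolated)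
Conditions: 2,4,4,6-tetrabromocyclohexa-2,5-dienone (TBCO, 1.05 equiv), CH2Cl2 (2 mM), 4 Å MS, −40 to 0 °C, dark
Reagents that add atoms: 2,4,4,6-tetrabromocyclohexa-2,5-dienone, O=C1C(Br)=CC(Br)(Br)C=C1Br
Why: Proposed new method: TBCO passes Br+ reversibly onto the olefins of 20; once it sits on C12=C13 (ion 21) the C7 hydroxyl attacks C12 from the side opposite bromine and tribromophenoxide removes the proton, so O–C12 and C13–Br arise in a single anti addition. The nearest known reaction types are halonium-induced 7-exo etherifications of simple alkenols to oxepanes and oxepenes with bulky halonium donors, and the haloperoxidase-mediated cyclisations of laurediol-type diols, neither of which is established as a selective preparative reaction on a skipped-diene hydroxy acetate. The one ring formed, the oxepene O/C7–C12, closes in the 7-exo mode: the Z C9=C10 bond inside the tether removes rotational freedom and turns O7 toward C12, and the seven-membered transition state should outrun 8-endo attack at the electronically similar C13. The C12/C13 relation is fixed stereospecifically by the E geometry (anti addition gives erythro), whereas the olefin face, hence 12R,13S rather than 12S,13R, is controlled by C7 through a chair-like transition state with the C6 and C13 side chains pseudo-equatorial, which leads to the cis-2,7 ring while the mismatched bromonium ion can revert. The step needs site selectivity against 5-endo closure onto C10 of a 9,10-bromonium ion and against the enyne: C12=C13 lies farthest from the two C–O dipoles and is thus the most electron-rich olefin, Z-homoallylic alcohols are sluggish 5-endo substrates, the enyne olefin is conjugated and electron-poor, and O6 is acetylated so that it cannot close a 5-exo tetrahydrofuran onto C9. High dilution, low temperature and the bulky, self-buffering donor are the remaining levers, and this is the one place where the route knowingly carries its risk.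

Compound list
1 | (4S,5S)-2,2-dimethyl-4,5-bis(tosyloxymethyl)-1,3-dioxolane (1,4-di-O-tosyl-2,3-O-isopropylidene-L-threitol, commercial, L-tartrate-derived) | Cc1ccc(cc1)S(=O)(=O)OC[C@@H]1OC(C)(C)O[C@H]1COS(=O)(=O)c1ccc(C)cc1 | starting material
2 | (2S,3S)-2,3-dihydroxybutane-1,4-diyl bis(4-methylbenzenesulfonate) | Cc1ccc(cc1)S(=O)(=O)OC[C@H](O)[C@@H](O)COS(=O)(=O)c1ccc(C)cc1 | intermediate
3 | (2S,2'S)-2,2'-bioxirane [(S,S)-diepoxybutane] | C1O[C@@H]1[C@@H]1CO1 | intermediate
4 | (trimethylsilyl)acetylene | C#C[Si](C)(C)C | starting material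
5 | (E)-1-bromopent-2-ene | CC/C=C/CBr | starting material
6 | trimethylsilylethynylmagnesium bromide | C[Si](C)(C)C#C[Mg]Br | intermediate (not isolated)
7 | trimethyl[(E)-hept-4-en-1-yn-1-yl]silane | C[Si](C)(C)C#CC/C=C/CC | intermediate
8 | (E)-hept-4-en-1-yne | C#CC/C=C/CC | intermediate
9 | lithium (E)-hept-4-en-1-ynide | [Li]C#CC/C=C/CC | intermediate (not isolated)
10 | (1S,6E)-1-[(2S)-oxiran-2-yl]non-6-en-3-yn-1-ol | C1O[C@@H]1[C@@H](O)CC#CC/C=C/CC | intermediate
11 | (1S,3Z,6E)-1-[(2S)-oxiran-2-yl]nona-3,6-dien-1-ol | C1O[C@@H]1[C@@H](O)C/C=C\C/C=C/CC | intermediate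
12 | tert-butyl(dimethyl){[(1S,3Z,6E)-1-[(2S)-oxiran-2-yl]nona-3,6-dien-1-yl]oxy}silane | C1O[C@@H]1[C@@H](O[Si](C)(C)C(C)(C)C)C/C=C\C/C=C/CC | intermediate
13 | 1,4-bis(trimethylsilyl)buta-1,3-diyne | C[Si](C)(C)C#CC#C[Si](C)(C)C | starting material
14 | lithium 4-(trimethylsilyl)buta-1,3-diynide | [Li]C#CC#C[Si](C)(C)C | intermediate (not isolated)
15 | (6S,7S,9Z,12E)-7-[(tert-butyldimethylsilyl)oxy]-1-(trimethylsilyl)pentadeca-9,12-diene-1,3-diyn-6-ol | C[Si](C)(C)C#CC#CC[C@H](O)[C@@H](O[Si](C)(C)C(C)(C)C)C/C=C\C/C=C/CC | intermediate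
16 | (3Z)-3-dicyclohexylboryl alkenyne, O6 bound as dicyclohexylborinate (syn adduct of Cy2BH to C3≡C4 of 15) | C[Si](C)(C)C#C/C(B(C1CCCCC1)C1CCCCC1)=C\C[C@H](OB(C1CCCCC1)C1CCCCC1)[C@@H](O[Si](C)(C)C(C)(C)C)C/C=C\C/C=C/CC | intermediate (not isolated)
17 | (3Z,6S,7S,9Z,12E)-7-[(tert-butyldimethylsilyl)oxy]-1-(trimethylsilyl)pentadeca-3,9,12-trien-1-yn-6-ol | C[Si](C)(C)C#C/C=C\C[C@H](O)[C@@H](O[Si](C)(C)C(C)(C)C)C/C=C\C/C=C/CC | intermediate
18 | (3Z,6S,7S,9Z,12E)-7-[(tert-butyldimethylsilyl)oxy]pentadeca-3,9,12-trien-1-yn-6-ol | C#C/C=C\C[C@H](O)[C@@H](O[Si](C)(C)C(C)(C)C)C/C=C\C/C=C/CC | intermediate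
19 | (3Z,6S,7S,9Z,12E)-7-[(tert-butyldimethylsilyl)oxy]pentadeca-3,9,12-trien-1-yn-6-yl acetate | C#C/C=C\C[C@H](OC(C)=O)[C@@H](O[Si](C)(C)C(C)(C)C)C/C=C\C/C=C/CC | intermediate
20 | (3Z,6S,7S,9Z,12E)-7-hydroxypentadeca-3,9,12-trien-1-yn-6-yl acetate | C#C/C=C\C[C@H](OC(C)=O)[C@@H](O)C/C=C\C/C=C/CC | intermediate (key-step precursor)
21 | (12S,13S)-12,13-bromonium ion of 20, tribromophenoxide as counter-ion | C#C/C=C\C[C@H](OC(C)=O)[C@@H](O)C/C=C\C[C@@H]1[Br+][C@H]1CC.[O-]c1c(Br)cc(Br)cc1Br | intermediate (not isolated)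
22 | (1S,3Z)-1-[(2S,7R)-7-[(1S)-1-bromopropyl]-2,3,6,7-tetrahydrooxepin-2-yl]hex-3-en-5-yn-1-yl acetate | C#C/C=C\C[C@H](OC(C)=O)[C@@H]1CC=CC[C@H]([C@@H](Br)CC)O1 | target

Total step count: 13.
Longest linear sequence: 11 steps (1, 2, 5–13). The branch 3, 4, 5–13 is equally long.

Steps most likely to fail

**Step 13 (bromoetherification).**
- Several things may go wrong. Bromonium capture may occur at the 9,10-olefin in the 5-endo sense. O7 may attack at C13 (8-endo). Facial discrimination may be poor, so that the trans ring competes. The cation may be captured intermolecularly before the slow medium-ring closure.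
- The fallback uses known chemistry only, sets out from 19 and comes back at 22.
- Shi epoxidation with the enantiomer of the fructose-derived ketone (made from L-sorbose) oxidises trans-disubstituted olefins much faster than cis olefins or the enyne. It should give the (12S,13S)-epoxy silyl ether F1.
- Pyridine-buffered HF·pyridine frees the hydroxy epoxide F2.
- Lewis-acid-promoted exo cyclisation of this Z-olefinic hydroxy epoxide (Eu(fod)3 in toluene, or (Bu3Sn)2O/Zn(OTf)2) is a known route to 2,7-disubstituted oxepenes. It opens C12 with inversion to the (12R,13S)-oxepenyl carbinol F3.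
- This alcohol has the configuration that a bromide displacement would invert to the wrong side, so it is corrected first. Dess–Martin oxidation gives the ethyl ketone F4, and L-Selectride at −78 °C, following the Felkin–Anh model for an α-alkoxy ketone, gives the syn (13R)-carbinol F5.
- An Appel-type bromination (CBr4, P(n-Oct)3, toluene, 70 °C) with inversion at C13 then gives 22.

**Step 9 (hydroboration–protonolysis).**
- The borane may also add to the skipped diene or to the silylated triple bond, and protonolysis of the alkenylborane may stay incomplete.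
- The fallback builds the Z olefin before the terminal alkyne is attached. It sets out from 12 and comes back at 17.
- Lithiated 4 with BF3·OEt2 opens 12 at C5 to the silyl alkynol F6, and K2CO3/MeOH gives the terminal alkynol F7.
- Double deprotonation (n-BuLi, −78 °C) followed by one equivalent of I2 gives the iodoalkyne F8.
- Diimide from 2-nitrobenzenesulfonohydrazide reduces the activated iodoalkyne syn, in preference to the internal olefins, to the Z-vinyl iodide F9.
- Sonogashira coupling of F9 with 4 (Pd(PPh3)4, CuI, Et2NH) proceeds with retention of geometry and gives 17.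

**Step 12 (release of O7–H).**
- The acetyl group may shift from O6 to O7 during desilylation, work-up or chromatography. That would hand the wrong hydroxyl to the bromonium ion.
- The fallback avoids any vicinal hydroxy acetate by acetylating only after ring closure. It sets out from 18 and comes back at 22.
- TBDPSCl/imidazole converts 18 into the bis-silyl ether F10.
- CSA in MeOH at 0 °C removes the more acid-labile TBS group selectively to give the C7 carbinol F11.
- TBCO under the conditions of step 13 closes the silyl-protected bromo-oxepene F12.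
- TBAF buffered with AcOH frees the C6 carbinol F13, and Ac2O/pyridine/DMAP gives 22.

Further compounds
F1 | step 13 | (3Z,6S,7S,9Z)-7-[(tert-butyldimethylsilyl)oxy]-11-[(2S,3S)-3-ethyloxiran-2-yl]undeca-3,9-dien-1-yn-6-yl acetate | C#C/C=C\C[C@H](OC(C)=O)[C@@H](O[Si](C)(C)C(C)(C)C)C/C=C\C[C@@H]1O[C@H]1CC
F2 | step 13 | (3Z,6S,7S,9Z)-11-[(2S,3S)-3-ethyloxiran-2-yl]-7-hydroxyundeca-3,9-dien-1-yn-6-yl acetate | C#C/C=C\C[C@H](OC(C)=O)[C@@H](O)C/C=C\C[C@@H]1O[C@H]1CC
F3 | step 13 | (1S,3Z)-1-[(2S,7R)-7-[(1S)-1-hydroxypropyl]-2,3,6,7-tetrahydrooxepin-2-yl]hex-3-en-5-yn-1-yl acetate | C#C/C=C\C[C@H](OC(C)=O)[C@@H]1CC=CC[C@H]([C@@H](O)CC)O1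
F4 | step 13 | (1S,3Z)-1-[(2S,7R)-7-propanoyl-2,3,6,7-tetrahydrooxepin-2-yl]hex-3-en-5-yn-1-yl acetate | C#C/C=C\C[C@H](OC(C)=O)[C@@H]1CC=CC[C@H](C(=O)CC)O1
F5 | step 13 | (1S,3Z)-1-[(2S,7R)-7-[(1R)-1-hydroxypropyl]-2,3,6,7-tetrahydrooxepin-2-yl]hex-3-en-5-yn-1-yl acetate | C#C/C=C\C[C@H](OC(C)=O)[C@@H]1CC=CC[C@H]([C@H](O)CC)O1
F6 | step 9 | (4S,5S,7Z,10E)-5-[(tert-butyldimethylsilyl)oxy]-1-(trimethylsilyl)trideca-7,10-dien-1-yn-4-ol | C[Si](C)(C)C#CC[C@H](O)[C@@H](O[Si](C)(C)C(C)(C)C)C/C=C\C/C=C/CC
F7 | step 9 | (4S,5S,7Z,10E)-5-[(tert-butyldimethylsilyl)oxy]trideca-7,10-dien-1-yn-4-ol | C#CC[C@H](O)[C@@H](O[Si](C)(C)C(C)(C)C)C/C=C\C/C=C/CC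
F8 | step 9 | (4S,5S,7Z,10E)-5-[(tert-butyldimethylsilyl)oxy]-1-iodotrideca-7,10-dien-1-yn-4-ol | IC#CC[C@H](O)[C@@H](O[Si](C)(C)C(C)(C)C)C/C=C\C/C=C/CC
F9 | step 9 | (1Z,4S,5S,7Z,10E)-5-[(tert-butyldimethylsilyl)oxy]-1-iodotrideca-1,7,10-trien-4-ol | I/C=C\C[C@H](O)[C@@H](O[Si](C)(C)C(C)(C)C)C/C=C\C/C=C/CC
F10 | step 12 | (3Z,6S,7S,9Z,12E)-7-[(tert-butyldimethylsilyl)oxy]-6-[(tert-butyldiphenylsilyl)oxy]pentadeca-3,9,12-trien-1-yne | C#C/C=C\C[C@H](O[Si](c1ccccc1)(c1ccccc1)C(C)(C)C)[C@@H](O[Si](C)(C)C(C)(C)C)C/C=C\C/C=C/CC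
F11 | step 12 | (3Z,6S,7S,9Z,12E)-6-[(tert-butyldiphenylsilyl)oxy]pentadeca-3,9,12-trien-1-yn-7-ol | C#C/C=C\C[C@H](O[Si](c1ccccc1)(c1ccccc1)C(C)(C)C)[C@@H](O)C/C=C\C/C=C/CC
F12 | step 12 | {[(1S,3Z)-1-[(2S,7R)-7-[(1S)-1-bromopropyl]-2,3,6,7-tetrahydrooxepin-2-yl]hex-3-en-5-yn-1-yl]oxy}(tert-butyl)diphenylsilane | C#C/C=C\C[C@H](O[Si](c1ccccc1)(c1ccccc1)C(C)(C)C)[C@@H]1CC=CC[C@H]([C@@H](Br)CC)O1
F13 | step 12 | (1S,3Z)-1-[(2S,7R)-7-[(1S)-1-bromopropyl]-2,3,6,7-tetrahydrooxepin-2-yl]hex-3-en-5-yn-1-ol | C#C/C=C\C[C@H](O)[C@@H]1CC=CC[C@H]([C@@H](Br)CC)O1
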